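One lost catalyst is my unit here: I count how much Z turns over for each L.X that falls into L.L.X.

    L + X → L.X (k1 = 0.732 /M/s)
    L + L.X → L.L.X (k2 = 0.0103 /M/s)
    Z.L.X → X + Q (k3 = 1.65 /s)
    Z + L.X ⇌ Z.L.X (K4 = 0.562 /M, k4 = 4.48 /M/s)

Z 1.2 M; L 3.00 M; X 32 mM

- the form that holds most of the catalyst when 50% of the Z are converted (L.L.X / Z.L.X / L.X / X)
- its share of the catalyst then

I write [Z] and [L] for the concentrations and E for the L.L.X formed. In this flask Z.L.X lasts 0.104 s, while L.X lasts 32.4 s against the leak, so I hold Z.L.X in steady state with L.X. Of the Z.L.X formed, 17.1% goes on to Q and the rest falls back. The capture constant times that share, over the leak constant, gives W = 74.6. W is the turnovers bought per lost catalyst at equal [Z] and [L], a selectivity factor; at any moment the count is W[Z]/[L].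

Each turnover takes one L, so [L] minus [Z] stays near 1.80 M. Summing the count along the run gives E as the drop in Z, plus that difference times the logarithm of charged over remaining Z, all over W.

Now the curve of E against conversion. It starts at one catalyst lost per 29.8 turnovers and steepens to one per 18.6 at 50%. At a third converted, E is 15.1 mM, just short of half the charge. At 50%, E is 24.8 mM, or 77.4% of the catalyst. The other forms share what remains, so I commit to L.L.X. The sum reaches 34.3 mM at 63.2% converted, so I expect the curve to level off below that conversion, at the charge of 32 mM.

The forecast says L.L.X at 77%, on the ground that “the competition between this leak and productive Z turnover is independent of how much active catalyst remains”. It puts the cost at roughly one catalyst per 50 to 75 turnovers, where my count runs from 29.8 down to 18.6.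

The flask gives L.L.X with 76.4% of the catalyst at 1.56 min, when L.X holds 15.2%. Now take the second flask, with twice the X. W = 74.6 contains no X, so I take the same cost of 24.8 mM, now out of 64.0 mM. If the catalyst outside L.L.X falls at a steady fractional rate, the time to 50% goes as the logarithm of charge over charge minus E, and this estimate gives a factor of 0.329. The run of that flask shows 0.333.

The numbers of this flask come from no measurement, and the outcome is calculated.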